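The data were computed for substances that don't exist, noise included.

A closed, stirred, isothermal vessel turns Q into Z over E, and the charge of G changes from flask to flask.

| flask | Q | E | G | remark | time |
|---|---|---|---|---|---|
| elm | 0.010 M | 2 µM | 4.2 µM | run made earlier |  |
| maple | 0.010 M | 2 µM | 17 µM | run made earlier |  |
| west | 0.010 M | 2.0 µM | 3.0 µM |  | 2.0 h |
| south | 0.010 M | 2.0 µM | 6.0 µM |  | 2.0 h |
| south-east | 0.010 M | 2.0 µM | 12 µM |  | 2.0 h |

| run | time / min | Z / % |
|---|---|---|
| elm | 6.00 | 5.5 |
| elm | 12.0 | 10.4 |
| elm | 25.0 | 20.1 |
| elm | 40.0 | 29.2 |
| elm | 80.0 | 48.2 |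
| maple | 8.00 | 2.2 |
| maple | 20.0 | 5.9 |
| maple | 40.0 | 12.0 |
| maple | 60.0 | 16.6 |
| maple | 80.0 | 21.7 |

(standard deviation of a reading: 0.3 percentage points)

* [Z] at the end for west, south, south-east, in this order
* the course of these numbers from the first flask to the last (hardly changes / rises all the way / falls, then rises / falls all the way / rises, then falls)

- "hardly changes" means that all values lie within two and a half points (for a concentration: within two and a half percent of the largest)

What do the two runs say? At nearly equal Z, elm stood at 10.4% after 12.0 min and maple at 12.0% after 40.0 min. As first-order constants these read 0.00915 min⁻¹ and 0.00320 min⁻¹, so elm runs faster than maple by a factor of 2.86, while its G is lower by a factor of 4.05.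

Your reading? My working assumption is that G holds E reversibly, and that the free share f of E sets the rate.

Then what must be found? The half-free level of G, the dissociation constant: the free G at which half of E is free, so that f = kd/(kd + free G). Taking free G as charged gives 2.67 µM. But E is charged at 2.0 µM, which is not small against elm's 4.2 µM of G. Putting that first answer back leaves free G of 2.98 µM in elm and 15.3 µM in maple, and the level becomes 3.62 µM.

That moved. Is it safe? It is a reading from two points, but the ratio to elm is what gets used. Going round twice, west's f runs 63.4%, then 61.5%, and elm's comes to 52.5%. Their ratio is 1.17, and the first level, with free G taken as charged, gave 1.21.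

And Z? The charges of Q and E match elm's, so I count elm-minutes: t times f over elm's f. With south at 42.7% and south-east at 25.6%, the 2.0 h become 141 min, 97.5 min and 58.5 min. Elm's last reading gives the constant 0.00822 min⁻¹.

Weak spot? On elm's clock, west and south lie beyond elm's last reading at 80.0 min, so they are extrapolated. My reckoning gives 0.00685 M, 0.00551 M and 0.00382 M.

The forecast, reading “G binding E reversibly”, gives 0.0066 M, 0.0053 M and 0.0037 M, lower than mine at each point, and its shape is falls all the way.

The flask gives 0.00676 M, 0.00544 M and 0.00380 M: falls all the way. In west at 2.00 h, E stands at 59.6% of the catalyst and J, an off-cycle form, at 40.4%.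

    Q + E → Z + E, rate k1*[Q]*[E]/(1 + ([Q]/Km1) + ([Z]/Kp1)) (32.0 mM, 12.0 mM, k = 12000 M⁻¹ min⁻¹)
    E + G ⇌ J, settled at all times (K = 3.10 × 10⁵ M⁻¹)

The level 3.62 µM goes once more to south, at 1.00 h: its reckoned f of 42.7% makes that time 48.8 min on elm's clock, which gives Z of 33.0%. South at 1.00 h holds Z of 33.7%.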